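**Retrosynthetic overview** (cembrane numbering: C1=C15 is the dihydrofuran double bond, C2 the O–CH, C16 the O–CH2, C17 the CH2OAc carbon, C7/C8 the oxirane)
1. Target ⇐ acetylation and ester reduction of the macrocyclic methyl 2,5-dihydrofuran-3-carboxylate.
2. Third ring, the 14-membered carbocycle: closed last at C10–C11 by a nickel-catalysed reductive coupling of an (E)-alkenyl bromide and a primary alkyl bromide (key bond).
3. Second ring, the 2,5-dihydrofuran: palladium-catalysed 5-endo cyclisation–methoxycarbonylation of a 2-substituted α-allenol (brings in C17).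
4. Allenol ⇐ catalytic asymmetric allenylboration (C1–C2 bond, C2 stereocentre) joining an epoxy enal (C2–C10) and a propargylic boronate (C1, C11–C16).
5. First ring, the (7S,8S)-oxirane: Shi epoxidation on the C2–C10 piece, which is built from 4-bromobut-1-yne, vinyl bromide and methyl acetoacetate; the boronate comes from pent-4-yn-1-ol.

Assumption: all catalysts, ligands and reagents are purchased, and the facial senses quoted for the L-fructose-derived Shi ketone and for (R)-TRIP follow the usual models (the mirror-image catalyst would be used if either proved opposite).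

**Step 1**
Reactants: 1 methyl acetoacetate
Product: 2 methyl (2E)-3-(trifluoromethanesulfonyloxy)but-2-enoate
Conditions: aq. Me4NOH, Tf2O, hexanes, 5 °C
Reagents that add atoms: trifluoromethanesulfonic anhydride, O=S(=O)(OS(=O)(=O)C(F)(F)F)C(F)(F)F
Why: Enol triflation of a β-keto ester, in which the non-chelated tetraalkylammonium enolate is O-sulfonylated to the (E)-enol triflate (OTf trans to CO2Me), fixing the later C3=C4 geometry.

**Step 2**
Reactants: 3 4-bromobut-1-yne
Product: 5 (3E)-6-bromo-4-methylhexa-1,3-diene, via alkenyldimethylalane 4 (not isolated)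
Conditions: Me3Al (2 equiv), Cp2ZrCl2 (0.25 equiv), CH2Cl2, rt; then CH2=CHBr, ZnCl2 (0.3 equiv), Pd(PPh3)4 (5 mol%), THF, rt
Reagents that add atoms: trimethylaluminium, C[Al](C)C; vinyl bromide, C=CBr
Why: Negishi zirconium-catalysed carboalumination (syn addition, methyl to the internal carbon) followed by palladium-catalysed alkenylalane–vinyl bromide cross-coupling with retention gives the (E)-trisubstituted diene and the C6–C7 bond, the primary bromide being inert to both.

**Step 3**
Reactants: 5 (3E)-6-bromo-4-methylhexa-1,3-diene; 2 methyl (2E)-3-(trifluoromethanesulfonyloxy)but-2-enoate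
Product: 7 methyl (2E,6E)-9-bromo-3,7-dimethylnona-2,6-dienoate, via B-alkyl-9-borabicyclononane 6 (not isolated)
Conditions: 9-BBN (1.1 equiv), THF, 0 °C to rt; then 2, PdCl2(dppf) (5 mol%), aq. K3PO4, DMF, rt
Reagents that add atoms: none
Why: 9-BBN hydroborates only the monosubstituted alkene of the diene at its terminus, and the B-alkyl Suzuki–Miyaura coupling with the activated enol triflate proceeds with retention to give the C4–C5 bond and the (E)-enoate.

**Step 4**
Reactants: 7 methyl (2E,6E)-9-bromo-3,7-dimethylnona-2,6-dienoate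
Product: 8 methyl (2E)-5-[(2S,3S)-3-(2-bromoethyl)-3-methyloxiran-2-yl]-3-methylpent-2-enoate
Conditions: L-fructose-derived Shi ketone (30 mol%), KHSO5 (as 2KHSO5·KHSO4·K2SO4), K2CO3, Bu4NHSO4, MeCN–CH2(OMe)2/aq. Na2B4O7 buffer, 0 °C
Reagents that add atoms: potassium peroxymonosulfate, [K+].OOS(=O)(=O)[O-]
Why: Shi asymmetric epoxidation, in which the chiral dioxirane attacks only the electron-rich trisubstituted alkene (the enoate is deactivated) through the spiro transition state, sets both oxirane centres (7S,8S) under catalyst control.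

**Step 5**
Reactants: 8 methyl (2E)-5-[(2S,3S)-3-(2-bromoethyl)-3-methyloxiran-2-yl]-3-methylpent-2-enoate
Product: 9 (2E)-5-[(2S,3S)-3-(2-bromoethyl)-3-methyloxiran-2-yl]-3-methylpent-2-en-1-ol
Conditions: i-Bu2AlH (2.2 equiv), CH2Cl2, −78 °C; aq. KNaC4H4O6 work-up
Reagents that add atoms: none
Why: 1,2-Reduction of the conjugated ester by the aluminium hydride at −78 °C leaves the trisubstituted epoxide and the alkyl bromide untouched.

**Step 6**
Reactants: 9 (2E)-5-[(2S,3S)-3-(2-bromoethyl)-3-methyloxiran-2-yl]-3-methylpent-2-en-1-ol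
Product: 10 (2E)-5-[(2S,3S)-3-(2-bromoethyl)-3-methyloxiran-2-yl]-3-methylpent-2-enal
Conditions: MnO2 (15 equiv), CH2Cl2, rt
Reagents that add atoms: none
Why: Chemoselective allylic alcohol oxidation with MnO2 gives the (E)-enal under neutral conditions.

**Step 7**
Reactants: 11 pent-4-yn-1-ol
Product: 13 (4E)-5-bromo-4-methylpent-4-en-1-ol, via bis(dimethylalumanyl) pentenolate 12 (not isolated)
Conditions: Me3Al (3 equiv), Cp2ZrCl2 (0.25 equiv), CH2Cl2, 0 °C to rt; then NBS, THF, −30 °C
Reagents that add atoms: trimethylaluminium, C[Al](C)C; N-bromosuccinimide, O=C1CCC(=O)N1Br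
Why: Negishi carboalumination followed by bromodealumination with retention gives the (E)-alkenyl bromide that carries the C11=C12 geometry.

**Step 8**
Reactants: 13 (4E)-5-bromo-4-methylpent-4-en-1-ol
Product: 14 (4E)-5-bromo-4-methylpent-4-enal
Conditions: Dess–Martin periodinane, NaHCO3, CH2Cl2, 0 °C to rt
Reagents that add atoms: none
Why: Buffered Dess–Martin oxidation of a primary alcohol to the aldehyde.

**Step 9**
Reactants: 14 (4E)-5-bromo-4-methylpent-4-enal
Product: 15 (1E)-1-bromo-2-methylhex-1-en-5-yne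
Conditions: dimethyl (1-diazo-2-oxopropyl)phosphonate, K2CO3, MeOH, 0 °C to rt
Reagents that add atoms: dimethyl (1-diazo-2-oxopropyl)phosphonate, CC(=O)C(=[N+]=[N-])P(=O)(OC)OC
Why: Ohira–Bestmann (Seyferth–Gilbert) homologation turns the aldehyde into the terminal alkyne, adding C15.

**Step 10**
Reactants: 15 (1E)-1-bromo-2-methylhex-1-en-5-yne
Product: 18 2-[(6E)-7-bromo-6-methylhept-6-en-2-yn-1-yl]-4,4,5,5-tetramethyl-1,3,2-dioxaborolane, via lithium acetylide 16 (not isolated), via lithium alkynyl(iodomethyl)borate 17 (not isolated)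
Conditions: LiN(i-Pr)2 (1.0 equiv), THF, −78 °C; then ICH2Bpin, −78 °C to rt
Reagents that add atoms: 2-(iodomethyl)-4,4,5,5-tetramethyl-1,3,2-dioxaborolane, ICB1OC(C)(C)C(C)(C)O1
Why: Matteson-type homologation, in which the acetylide (only the alkyne C–H is removed by one equivalent of amide base) adds to boron and 1,2-migration with loss of iodide gives the γ-substituted propargylic boronate, adding C16.

**Step 11**
Reactants: 10 (2E)-5-[(2S,3S)-3-(2-bromoethyl)-3-methyloxiran-2-yl]-3-methylpent-2-enal; 18 2-[(6E)-7-bromo-6-methylhept-6-en-2-yn-1-yl]-4,4,5,5-tetramethyl-1,3,2-dioxaborolane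
Product: 20 (4S,5E)-3-[(3E)-4-bromo-3-methylbut-3-en-1-yl]-8-[(2S,3S)-3-(2-bromoethyl)-3-methyloxiran-2-yl]-6-methylocta-1,2,5-trien-4-ol, via O-pinacolboryl allenol 19 (not isolated)
Conditions: (R)-TRIP (10 mol%), 4 Å MS, toluene, −20 °C; aq. NaHCO3 work-up
Reagents that add atoms: none
Why: Chiral phosphoric acid-catalysed allenylboration, an SE2′ transfer of the propargylic boronate through a closed six-membered transition state to the Re face of the enal, forms the C1–C2 bond, the 2-substituted α-allenol and the carbinol centre (2S in the target) under catalyst control.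

**Step 12**
Reactants: 20 (4S,5E)-3-[(3E)-4-bromo-3-methylbut-3-en-1-yl]-8-[(2S,3S)-3-(2-bromoethyl)-3-methyloxiran-2-yl]-6-methylocta-1,2,5-trien-4-ol
Product: 21 methyl (5S)-4-[(3E)-4-bromo-3-methylbut-3-en-1-yl]-5-{(1E)-4-[(2S,3S)-3-(2-bromoethyl)-3-methyloxiran-2-yl]-2-methylbut-1-en-1-yl}-2,5-dihydrofuran-3-carboxylate
Conditions: Pd(OAc)2 (10 mol%), p-benzoquinone (2 equiv), NaOAc (0.5 equiv), CO (1 atm), MeOH–THF (1:3), 0 °C to rt
Reagents that add atoms: carbon monoxide, [C-]#[O+]; methanol, CO
Why: Oxypalladation–alkoxycarbonylation, in which divalent palladium activates the terminal allene bond, the hydroxyl closes 5-endo onto the CH2 terminus, and CO insertion and methanolysis of the dihydrofuranyl–palladium species give the ester while benzoquinone returns zerovalent palladium to the divalent state; the carbinol centre is not touched and the acetate buffer protects the epoxide.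

**Step 13**
Reactants: 21 methyl (5S)-4-[(3E)-4-bromo-3-methylbut-3-en-1-yl]-5-{(1E)-4-[(2S,3S)-3-(2-bromoethyl)-3-methyloxiran-2-yl]-2-methylbut-1-en-1-yl}-2,5-dihydrofuran-3-carboxylate
Product: 22 methyl (2S,7S,8S,3E,11E)-2,16:7,8-diepoxycembra-1(15),3,11-trien-17-oate
Conditions: NiBr2(MeOCH2CH2OMe) (20 mol%), 4,4′-di-tert-butyl-2,2′-bipyridine (24 mol%), Mn powder (3 equiv), NaI (0.5 equiv), DMA, 40 °C, syringe-pump addition of 21 over 12 h (final 2 mM)
Reagents that add atoms: none
Why: Proposed new method: an intramolecular nickel-catalysed reductive cross-electrophile coupling closes the 14-membered carbocycle at C10–C11, the reasoning being that zerovalent nickel–bipyridine inserts first into the alkenyl C–Br bond, a monovalent nickel halide abstracts halogen from the primary alkyl bromide (iodide after exchange with NaI) to give a primary radical two carbons away from the oxirane (so no ring opening), this radical is captured by the alkenylnickel of the same molecule under high dilution, and the resulting trivalent nickel reductively eliminates with retention of the (E)-geometry while Mn returns nickel to the low-valent state; the closest known reaction type is the intermolecular nickel-catalysed reductive coupling of alkenyl bromides with primary alkyl bromides.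

**Step 14**
Reactants: 22 methyl (2S,7S,8S,3E,11E)-2,16:7,8-diepoxycembra-1(15),3,11-trien-17-oate
Product: 23 (2S,7S,8S,3E,11E)-2,16:7,8-diepoxycembra-1(15),3,11-trien-17-ol
Conditions: i-Bu2AlH (2.5 equiv), CH2Cl2, −78 °C; aq. KNaC4H4O6 work-up
Reagents that add atoms: none
Why: Hydride reduction of the conjugated ester to the primary allylic alcohol at −78 °C, which a trisubstituted epoxide tolerates.

**Step 15**
Reactants: 23 (2S,7S,8S,3E,11E)-2,16:7,8-diepoxycembra-1(15),3,11-trien-17-ol
Product: 24 (2S,7S,8S,3E,11E)-17-acetoxy-2,16:7,8-diepoxycembra-1(15),3,11-triene (CNP0140293.1)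
Conditions: Ac2O, pyridine, DMAP (cat.), CH2Cl2, 0 °C
Reagents that add atoms: acetic anhydride, CC(=O)OC(C)=O
Why: DMAP-catalysed acetylation of the primary alcohol under mild basic conditions gives the target.

**Compound list**
1 | methyl acetoacetate (methyl 3-oxobutanoate) | CC(=O)CC(=O)OC | starting material
2 | methyl (2E)-3-(trifluoromethanesulfonyloxy)but-2-enoate | COC(=O)/C=C(\C)OS(=O)(=O)C(F)(F)F | intermediate
3 | 4-bromobut-1-yne | BrCCC#C | starting material
4 | [(1E)-4-bromo-2-methylbut-1-en-1-yl]dimethylalane (not isolated) | C[Al](C)/C=C(\C)CCBr | intermediate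
5 | (3E)-6-bromo-4-methylhexa-1,3-diene | C=C/C=C(\C)CCBr | intermediate
6 | 9-[(3E)-6-bromo-4-methylhex-3-en-1-yl]-9-borabicyclo[3.3.1]nonane (not isolated) | BrCC/C(C)=C/CCB1C2CCCC1CCC2 | intermediate
7 | methyl (2E,6E)-9-bromo-3,7-dimethylnona-2,6-dienoate | COC(=O)/C=C(\C)CC/C=C(\C)CCBr | intermediate
8 | methyl (2E)-5-[(2S,3S)-3-(2-bromoethyl)-3-methyloxiran-2-yl]-3-methylpent-2-enoate | COC(=O)/C=C(\C)CC[C@@H]1O[C@@]1(C)CCBr | intermediate
9 | (2E)-5-[(2S,3S)-3-(2-bromoethyl)-3-methyloxiran-2-yl]-3-methylpent-2-en-1-ol | OC/C=C(\C)CC[C@@H]1O[C@@]1(C)CCBr | intermediate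
10 | (2E)-5-[(2S,3S)-3-(2-bromoethyl)-3-methyloxiran-2-yl]-3-methylpent-2-enal | O=C/C=C(\C)CC[C@@H]1O[C@@]1(C)CCBr | intermediate
11 | pent-4-yn-1-ol | C#CCCCO | starting material
12 | dimethylaluminium (4E)-5-(dimethylalumanyl)-4-methylpent-4-en-1-olate (not isolated) | C[Al](C)/C=C(\C)CCCO[Al](C)C | intermediate
13 | (4E)-5-bromo-4-methylpent-4-en-1-ol | OCCC/C(C)=C/Br | intermediate
14 | (4E)-5-bromo-4-methylpent-4-enal | O=CCC/C(C)=C/Br | intermediate
15 | (1E)-1-bromo-2-methylhex-1-en-5-yne | C#CCC/C(C)=C/Br | intermediate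
16 | lithium (5E)-6-bromo-5-methylhex-5-en-1-yn-1-ide (not isolated) | [Li]C#CCC/C(C)=C/Br | intermediate
17 | lithium [(5E)-6-bromo-5-methylhex-5-en-1-yn-1-yl](iodomethyl)pinacolatoborate (not isolated) | [Li+].Br/C=C(\C)CCC#C[B-]1(CI)OC(C)(C)C(C)(C)O1 | intermediate
18 | 2-[(6E)-7-bromo-6-methylhept-6-en-2-yn-1-yl]-4,4,5,5-tetramethyl-1,3,2-dioxaborolane | Br/C=C(\C)CCC#CCB1OC(C)(C)C(C)(C)O1 | intermediate
19 | O-(4,4,5,5-tetramethyl-1,3,2-dioxaborolan-2-yl) derivative of allenol 20 (not isolated) | Br/C=C(\C)CCC(=C=C)[C@@H](OB1OC(C)(C)C(C)(C)O1)/C=C(\C)CC[C@@H]2O[C@@]2(C)CCBr | intermediate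
20 | (4S,5E)-3-[(3E)-4-bromo-3-methylbut-3-en-1-yl]-8-[(2S,3S)-3-(2-bromoethyl)-3-methyloxiran-2-yl]-6-methylocta-1,2,5-trien-4-ol | Br/C=C(\C)CCC(=C=C)[C@@H](O)/C=C(\C)CC[C@@H]1O[C@@]1(C)CCBr | intermediate
21 | methyl (5S)-4-[(3E)-4-bromo-3-methylbut-3-en-1-yl]-5-{(1E)-4-[(2S,3S)-3-(2-bromoethyl)-3-methyloxiran-2-yl]-2-methylbut-1-en-1-yl}-2,5-dihydrofuran-3-carboxylate | COC(=O)C1=C(CC/C(C)=C/Br)[C@H](/C=C(\C)CC[C@@H]2O[C@@]2(C)CCBr)OC1 | intermediate
22 | methyl (2S,7S,8S,3E,11E)-2,16:7,8-diepoxycembra-1(15),3,11-trien-17-oate (target skeleton with CO2Me in place of CH2OAc) | COC(=O)C1=C2CC/C(C)=C/CC[C@]3(C)O[C@H]3CC/C(C)=C/[C@@H]2OC1 | intermediate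
23 | (2S,7S,8S,3E,11E)-2,16:7,8-diepoxycembra-1(15),3,11-trien-17-ol | OCC1=C2CC/C(C)=C/CC[C@]3(C)O[C@H]3CC/C(C)=C/[C@@H]2OC1 | intermediate
24 | (2S,7S,8S,3E,11E)-17-acetoxy-2,16:7,8-diepoxycembra-1(15),3,11-triene | CC(=O)OCC1=C2CC/C(C)=C/CC[C@]3(C)O[C@H]3CC/C(C)=C/[C@@H]2OC1 | target

**Step count and risks**
Total: 15 steps. Longest linear sequence: 10 steps (2, 3, 4, 5, 6, 11, 12, 13, 14, 15; the path from 1 through steps 1, 3–6, 11–15 is also 10), which is two thirds of the total.

Steps most likely to fail: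

- **Step 13 (the proposed new macrocyclisation).** Risks are oligomerisation, hydrodehalogenation, and attack of low-valent nickel or the manganese salts on the epoxide or the allylic ether. The fallback uses known chemistry and replaces the radical cross-electrophile manifold by a pre-formed organozinc and palladium. It sets out from 21: NaI in acetone at 40 °C exchanges only the primary bromide to give methyl (5S)-4-[(3E)-4-bromo-3-methylbut-3-en-1-yl]-5-{(1E)-4-[(2S,3S)-3-(2-iodoethyl)-3-methyloxiran-2-yl]-2-methylbut-1-en-1-yl}-2,5-dihydrofuran-3-carboxylate F5. Activated Zn dust in DMA at 40 °C inserts only into the C(sp3)–I bond to give the alkylzinc iodide F6, which is added by syringe pump to Pd2(dba)3/SPhos in THF–DMA at 50 °C (intramolecular Negishi alkyl–alkenyl coupling). This comes back to the route at 22.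

- **Step 12 (cyclisation–methoxycarbonylation).** Risks are ketone-forming dimerisation of the acylpalladium species, carbonylation at the alkenyl bromide by stray zerovalent palladium, and acid-induced epoxide opening. The fallback separates ring closure from carbonylation. It sets out from 20: NIS in CH2Cl2 at 0 °C gives 5-endo iodocyclisation to (2S)-3-[(3E)-4-bromo-3-methylbut-3-en-1-yl]-2-{(1E)-4-[(2S,3S)-3-(2-bromoethyl)-3-methyloxiran-2-yl]-2-methylbut-1-en-1-yl}-4-iodo-2,5-dihydrofuran F4. Methoxycarbonylation with Pd(PPh3)4, CO (1 atm), MeOH and Et3N in DMF at 45 °C then takes place at the alkenyl iodide, which adds to zerovalent palladium far faster than the alkenyl or alkyl bromide. This comes back to the route at 21.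

- **Step 11 (asymmetric allenylboration).** Risks are modest enantiocontrol with a β,β-disubstituted enal and acid-sensitivity of the epoxide toward the phosphoric acid. The fallback sets the carbinol centre by reduction instead of by C–C bond formation. It sets out from 10 and 18: without catalyst (toluene, 40 °C) the addition gives borate 19 together with the O-pinacolboryl derivative of the C4 epimer F1, and after work-up a mixture of 20 and (4R,5E)-3-[(3E)-4-bromo-3-methylbut-3-en-1-yl]-8-[(2S,3S)-3-(2-bromoethyl)-3-methyloxiran-2-yl]-6-methylocta-1,2,5-trien-4-ol F2. Buffered Dess–Martin oxidation converges both epimers on (5E)-3-[(3E)-4-bromo-3-methylbut-3-en-1-yl]-8-[(2S,3S)-3-(2-bromoethyl)-3-methyloxiran-2-yl]-6-methylocta-1,2,5-trien-4-one F3. CBS reduction ((R)-2-methyl-CBS-oxazaborolidine, catecholborane, toluene, −78 °C, the α-branched allenyl group acting as the large substituent) then sets the carbinol centre under reagent control. This comes back to the route at 20.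

**Further compounds**
F1 | step 11 | O-(4,4,5,5-tetramethyl-1,3,2-dioxaborolan-2-yl) derivative of the (4R)-epimer of 20 (not isolated) | Br/C=C(\C)CCC(=C=C)[C@H](OB1OC(C)(C)C(C)(C)O1)/C=C(\C)CC[C@@H]2O[C@@]2(C)CCBr
F2 | step 11 | (4R,5E)-3-[(3E)-4-bromo-3-methylbut-3-en-1-yl]-8-[(2S,3S)-3-(2-bromoethyl)-3-methyloxiran-2-yl]-6-methylocta-1,2,5-trien-4-ol | Br/C=C(\C)CCC(=C=C)[C@H](O)/C=C(\C)CC[C@@H]1O[C@@]1(C)CCBr
F3 | step 11 | (5E)-3-[(3E)-4-bromo-3-methylbut-3-en-1-yl]-8-[(2S,3S)-3-(2-bromoethyl)-3-methyloxiran-2-yl]-6-methylocta-1,2,5-trien-4-one | Br/C=C(\C)CCC(=C=C)C(=O)/C=C(\C)CC[C@@H]1O[C@@]1(C)CCBr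
F4 | step 12 | (2S)-3-[(3E)-4-bromo-3-methylbut-3-en-1-yl]-2-{(1E)-4-[(2S,3S)-3-(2-bromoethyl)-3-methyloxiran-2-yl]-2-methylbut-1-en-1-yl}-4-iodo-2,5-dihydrofuran | IC1=C(CC/C(C)=C/Br)[C@H](/C=C(\C)CC[C@@H]2O[C@@]2(C)CCBr)OC1
F5 | step 13 | methyl (5S)-4-[(3E)-4-bromo-3-methylbut-3-en-1-yl]-5-{(1E)-4-[(2S,3S)-3-(2-iodoethyl)-3-methyloxiran-2-yl]-2-methylbut-1-en-1-yl}-2,5-dihydrofuran-3-carboxylate | COC(=O)C1=C(CC/C(C)=C/Br)[C@H](/C=C(\C)CC[C@@H]2O[C@@]2(C)CCI)OC1
F6 | step 13 | alkylzinc iodide from F5 (iodozincioethyl in place of iodoethyl; not isolated) | COC(=O)C1=C(CC/C(C)=C/Br)[C@H](/C=C(\C)CC[C@@H]2O[C@@]2(C)CC[Zn]I)OC1
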